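**Plan**
1. Retrosynthesis: the C3' hydroxyl is traced back to a C3' bromide; the benzene ring is then cut at C5'–C6' and C3'–C4' (with CO2 restored between C3' and C6'), which leads to methyl 3-bromocoumalate and a bis(silyl) ketene acetal carrying the decalin.
2. Enabling feature: in the arene (C1' ester, C3' and C4' hydroxyls, C5' bearing benzylic C11 on decalin C9) the C4' oxygen is para to the ester and flanked by C3'–O and C5'–CH2. This is the pattern a ketene acetal leaves on a 3-substituted 5-carbomethoxy-2-pyrone (pyrone C5 becomes C1', C3 becomes C3', acetal carbon becomes C4', acetal β-carbon becomes C5').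
3. The ketene acetal comes from the C17 acid HO2C–CH2–C11H2–C9, reached from (−)-sclareol by degrading the side chain (C14, C15, C16 removed) and dehydrating the 8-hydroxyl to the 7-ene.
4. Forward order: rings A and B are taken intact from sclareol; the aromatic ring is built in the penultimate step by [4+2] addition, loss of CO2 and loss of silanol; the bromide is exchanged for hydroxyl last.
5. Stereochemistry: C5, C9 and C10 (5α-H, 9α-H, 10β-CH3) come unchanged from sclareol; no stereocentre is created, and only the position of the ring B double bond and the orientation of the cycloaddition have to be controlled.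

Key step: step 7

Assumption: labdane numbering is kept for the decalin part (C9 carries the chain, C11 is the future benzylic carbon, C12 the α-carbon and C13 the carboxyl carbon of the acid), with primed numbers for the arene.
Assumption: the bromine adduct of methyl coumalate is written as the 3,4-dibromide (a 3,6-dibromide would lose HBr to the same bromopyrone), and the sp3 ring centres of the transient cycloaddition intermediates are left undefined because they disappear on aromatisation.

**Route**

Step 1
Reactants: 1 (−)-sclareol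
Product: 2 8α-hydroxy-14,15-dinorlabdan-13-one
Conditions: KMnO4, MgSO4, acetone/H2O, 0 °C → rt
Reagents that add atoms: none
Why: Permanganate oxidative cleavage of the tertiary vinyl carbinol removes C14 and C15 and leaves the C13 methyl ketone (its oxygen is the former 13-OH), while the tertiary 8-hydroxyl and the saturated decalin are inert and no ring stereocentre is touched.

Step 2
Reactants: 2 8α-hydroxy-14,15-dinorlabdan-13-one
Product: 4 8α-hydroxy-14,15,16-trinorlabdan-13-oic acid, via tribromomethyl ketone 3 (not isolated)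
Conditions: Br2, NaOH, 1,4-dioxane/H2O, 0 °C → rt; then 1 M HCl to pH 3, 0 °C
Reagents that add atoms: sodium hydroxide, [Na+].[OH-]
Why: Haloform reaction: exhaustive α-bromination of the methyl group and hydroxide attack on the carbonyl expel bromoform and shorten the chain to the C17 acid, leaving the 8-hydroxyl and all stereocentres untouched.

Step 3
Reactants: 4 8α-hydroxy-14,15,16-trinorlabdan-13-oic acid
Product: 6 methyl 14,15,16-trinorlabd-7-en-13-oate, via methyl hydroxy ester 5 (not isolated)
Conditions: conc. H2SO4, MeOH, reflux; chromatography on AgNO3-impregnated SiO2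
Reagents that add atoms: methanol, CO
Why: Fischer esterification is followed by E1 dehydration, in which the tertiary C8 cation should lose mainly a C7 proton to give the trisubstituted ring alkene; the 8(17) and 8(9) isomers are to be removed by argentation chromatography, and C9 keeps its hydrogen and configuration in the 7-ene.

Step 4
Reactants: 6 methyl 14,15,16-trinorlabd-7-en-13-oate
Product: 7 14,15,16-trinorlabd-7-en-13-oic acid
Conditions: LiOH·H2O, THF/MeOH/H2O, 40 °C; then 1 M HCl to pH 4, 0 °C
Reagents that add atoms: lithium hydroxide, [Li+].[OH-]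
Why: Ester saponification of an unhindered methyl ester; the brief cold acidification should leave the acid-sensitive 7-ene in place.

Step 5
Reactants: 7 14,15,16-trinorlabd-7-en-13-oic acid
Product: 9 2-(drim-7-en-11-yl)-1,1-bis(trimethylsilyloxy)ethene, via dilithium enediolate 8 (not isolated)
Conditions: LiN(iPr)2 (2.2 equiv), THF, −78 → 0 °C; Me3SiCl (2.5 equiv), −78 °C → rt; pentane, filtration under Ar, used crude
Reagents that add atoms: chlorotrimethylsilane, C[Si](C)(C)Cl
Why: Double deprotonation of the acid gives the enediolate, which the hard silyl chloride should silylate on both oxygens (bis-silyl ketene acetal formation); the two oxygen substituents are identical, so no alkene geometry arises, and C9 is not acidic.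

Step 6
Reactants: 10 methyl coumalate
Product: 12 methyl 3-bromocoumalate, via dibromide 11 (not isolated)
Conditions: Br2, CH2Cl2, 0 °C → rt; then Et3N, 0 °C
Reagents that add atoms: bromine, BrBr
Why: Bromine addition followed by dehydrobromination amounts to electrophilic substitution at C3, the only nucleophilic ring position left once C5 carries the ester.

Step 7
Reactants: 9 2-(drim-7-en-11-yl)-1,1-bis(trimethylsilyloxy)ethene; 12 methyl 3-bromocoumalate
Product: 16 methyl 3-bromo-5-(drim-7-en-11-yl)-4-hydroxybenzoate, via bridged lactone 13 (not isolated), via cyclohexadiene 14 (not isolated), via aryl silyl ether 15 (not isolated)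
Conditions: 9 (1.5 equiv), PhMe, 25 → 110 °C, sealed tube, Ar; then K2CO3 (cat.), MeOH, 0 °C
Reagents that add atoms: none
Why: The electron-poor diene of 12 (C3=C4–C5=C6, lowered by the lactone, the ester and bromine) and the electron-rich ketene acetal 9 should combine in an inverse-electron-demand Diels–Alder reaction, probably asynchronous, with the acetal β-carbon (C12) bonding to pyrone C6 ahead of the acetal carbon (C13) bonding to C3; the closest known reactions are the cycloadditions of methyl coumalate and of 3-bromo-2-pyrones with ketene acetals and enol ethers that end in benzoates. The six-membered carbocycle is closed by this intermolecular [4+2] addition (bonds C5'–C6' and C3'–C4'), giving bridged lactone 13. Retro-[4+2] loss of CO2 from 13 gives diene 14, 1,2-elimination of Me3SiOH across C4'–C5' aromatises it to 15, and methanolysis of the aryl silyl ether frees phenol 16. No stereocentre is created: the three sp3 ring centres of 13 are transient and vanish on aromatisation, and C5, C9 and C10 lie outside the reacting system. The only selectivity needed is orientation, and matched polarity secures it: C6 is the electrophilic terminus (β to the ester, vinylogous to the lactone carbonyl) and the acetal β-carbon the nucleophilic one, so oxygen ends para to the ester and next to bromine. The trisubstituted, electronically neutral 7-ene should not compete as a dienophile.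

Step 8
Reactants: 16 methyl 3-bromo-5-(drim-7-en-11-yl)-4-hydroxybenzoate
Product: 18 methyl 3-(drim-7-en-11-yl)-4,5-dihydroxybenzoate, via aryl boronate 17 (not isolated)
Conditions: Pd(dppf)Cl2 (5 mol %), B2pin2, KOAc, 1,4-dioxane, 90 °C; then NaBO3·4H2O, THF/H2O, 0 °C → rt; pH 6 buffer work-up under Ar
Reagents that add atoms: sodium perborate, [Na+].[O-]OB=O
Why: Miyaura borylation (zerovalent palladium formed in situ inserts into C3'–Br, acetate-assisted transmetalation with the diboron) followed by perborate oxidation of the C–B bond with 1,2-aryl shift to oxygen should give the catechol; the weakly basic, acid-free conditions spare the methyl ester and avoid phenol-to-alkene cyclisation at C8.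

**Compound list**

1 | (−)-sclareol, (13R)-labd-14-ene-8α,13-diol | C=C[C@](C)(O)CC[C@H]1[C@](C)(O)CC[C@H]2C(C)(C)CCC[C@]12C | starting material
2 | 8α-hydroxy-14,15-dinorlabdan-13-one (5α-H, 9α-H, 10β-CH3) | CC(=O)CC[C@H]1[C@](C)(O)CC[C@H]2C(C)(C)CCC[C@]12C | intermediate
3 | 16,16,16-tribromo-8α-hydroxy-14,15-dinorlabdan-13-one | BrC(Br)(Br)C(=O)CC[C@H]1[C@](C)(O)CC[C@H]2C(C)(C)CCC[C@]12C | intermediate
4 | 8α-hydroxy-14,15,16-trinorlabdan-13-oic acid | OC(=O)CC[C@H]1[C@](C)(O)CC[C@H]2C(C)(C)CCC[C@]12C | intermediate
5 | methyl 8α-hydroxy-14,15,16-trinorlabdan-13-oate | COC(=O)CC[C@H]1[C@](C)(O)CC[C@H]2C(C)(C)CCC[C@]12C | intermediate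
6 | methyl 14,15,16-trinorlabd-7-en-13-oate (5S,9S,10S) | COC(=O)CC[C@H]1C(C)=CC[C@H]2C(C)(C)CCC[C@]12C | intermediate
7 | 14,15,16-trinorlabd-7-en-13-oic acid, i.e. 3-(drim-7-en-11-yl)propanoic acid counting C11 as C3 | OC(=O)CC[C@H]1C(C)=CC[C@H]2C(C)(C)CCC[C@]12C | intermediate
8 | dilithium enediolate of acid 7 | [Li+].[Li+].[O-]C([O-])=CC[C@H]1C(C)=CC[C@H]2C(C)(C)CCC[C@]12C | intermediate
9 | 2-(drim-7-en-11-yl)-1,1-bis(trimethylsilyloxy)ethene, the bis(trimethylsilyl) ketene acetal of acid 7 | C[Si](C)(C)OC(O[Si](C)(C)C)=CC[C@H]1C(C)=CC[C@H]2C(C)(C)CCC[C@]12C | intermediate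
10 | methyl coumalate, methyl 2-oxo-2H-pyran-5-carboxylate | COC(=O)C1=COC(=O)C=C1 | starting material
11 | methyl 3,4-dibromo-2-oxo-3,4-dihydro-2H-pyran-5-carboxylate | COC(=O)C1=COC(=O)C(Br)C1Br | intermediate
12 | methyl 3-bromocoumalate, methyl 3-bromo-2-oxo-2H-pyran-5-carboxylate | COC(=O)C1=COC(=O)C(Br)=C1 | intermediate
13 | methyl 4-bromo-6-(drim-7-en-11-yl)-3-oxo-5,5-bis(trimethylsilyloxy)-2-oxabicyclo[2.2.2]oct-7-ene-7-carboxylate (diastereomer mixture at the bicycle) | COC(=O)C1=CC2(Br)C(=O)OC1C(C[C@H]3C(C)=CC[C@H]4C(C)(C)CCC[C@]34C)C2(O[Si](C)(C)C)O[Si](C)(C)C | intermediate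
14 | methyl 5-bromo-3-(drim-7-en-11-yl)-4,4-bis(trimethylsilyloxy)cyclohexa-1,5-diene-1-carboxylate | COC(=O)C1=CC(C[C@H]2C(C)=CC[C@H]3C(C)(C)CCC[C@]23C)C(O[Si](C)(C)C)(O[Si](C)(C)C)C(Br)=C1 | intermediate
15 | methyl 3-bromo-5-(drim-7-en-11-yl)-4-(trimethylsilyloxy)benzoate | COC(=O)c1cc(Br)c(O[Si](C)(C)C)c(C[C@H]2C(C)=CC[C@H]3C(C)(C)CCC[C@]23C)c1 | intermediate
16 | methyl 3-bromo-5-(drim-7-en-11-yl)-4-hydroxybenzoate | COC(=O)c1cc(Br)c(O)c(C[C@H]2C(C)=CC[C@H]3C(C)(C)CCC[C@]23C)c1 | intermediate
17 | methyl 3-(drim-7-en-11-yl)-4-hydroxy-5-(4,4,5,5-tetramethyl-1,3,2-dioxaborolan-2-yl)benzoate | COC(=O)c1cc(B4OC(C)(C)C(C)(C)O4)c(O)c(C[C@H]2C(C)=CC[C@H]3C(C)(C)CCC[C@]23C)c1 | intermediate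
18 | methyl 3-(drim-7-en-11-yl)-4,5-dihydroxybenzoate, (5S,9S,10S), CNP0193946.2 | COC(=O)c1cc(O)c(O)c(C[C@H]2C(C)=CC[C@H]3C(C)(C)CCC[C@]23C)c1 | target

**Count and risks**

Total step count: 8. Longest linear sequence: 7 steps (steps 1–5, 7, 8); step 6 is a one-step branch.

1. Step 7. What may go wrong: the first C–C bond (acetal β-carbon to C6) may form without ring closure at the crowded, bromine-bearing C3, so that silyl transfer and opening of the pyrone take over; silanol released on aromatisation may also protodesilylate unreacted ketene acetal. The fallback sets out from 9 and starting material 10 and comes back at target 18, so steps 6 and 8 fall away. Compound 9 is heated with methyl coumalate 10 itself, whose C3 is unhindered, under the conditions of step 7. Through the bromine-free bridged lactone F1, the cyclohexadiene F2 and the aryl silyl ether F3 this should give methyl 3-(drim-7-en-11-yl)-4-hydroxybenzoate F4. Magnesium-mediated ortho-formylation at the only free ortho position (MgCl2, Et3N, paraformaldehyde, MeCN, reflux) should give the salicylaldehyde F5. Dakin oxidation (Na2CO3·1.5H2O2, THF/H2O, rt), through the aryl formate F6, should then deliver 18.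

2. Step 3. What may go wrong: unselective proton loss from the C8 cation and acid-driven drift of the double bond into the 8(9) position, leaving isomers that argentation chromatography does not fully resolve. The fallback sets out from 4 and comes back at 6. Acid-free methylation of 4 (MeI, K2CO3, DMF) gives 5, this time isolated. Treatment with SOCl2 and pyridine in CH2Cl2 at −78 °C, an E2 process that should take a methyl hydrogen anti to the equatorial leaving group, gives the exocyclic alkene methyl 14,15,16-trinorlabd-8(17)-en-13-oate F7. Ozonolysis (O3, CH2Cl2, −78 °C; then Me2S), through the ozonide F8, gives the 8-ketone F9. Kinetic deprotonation at the C7 methylene (LiN(iPr)2, THF, −78 °C) gives the lithium enolate F10, which PhNTf2 traps as the 7-en-8-yl triflate F11. Iron-catalysed cross-coupling with MeMgBr (Fe(acac)3, THF/NMP, −30 °C) then installs the C8 methyl and gives 6 with the double bond fixed between C7 and C8.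

3. Step 8. What may go wrong: slow oxidative addition and protodebromination at the phenoxide-flanked C–Br bond, and over-oxidation of the catechol while peroxide is present. The fallback sets out from 16 and comes back at 18. Benzylation (BnBr, K2CO3, DMF) gives the benzyl ether F12. Palladium-catalysed C–O coupling with benzaldoxime as hydroxide surrogate (Pd2(dba)3, tBuBrettPhos, Cs2CO3, DMF, 80 °C) proceeds through the O-aryl oxime F13, which fragments to the monobenzyl catechol F14. Transfer hydrogenolysis (Pd/C, 1,4-cyclohexadiene, EtOH, rt), which should spare the hindered trisubstituted alkene, gives 18 without any peroxide.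

**Further compounds**

F1 | step 7 | methyl 6-(drim-7-en-11-yl)-3-oxo-5,5-bis(trimethylsilyloxy)-2-oxabicyclo[2.2.2]oct-7-ene-7-carboxylate | COC(=O)C1=CC2C(=O)OC1C(C[C@H]3C(C)=CC[C@H]4C(C)(C)CCC[C@]34C)C2(O[Si](C)(C)C)O[Si](C)(C)C
F2 | step 7 | methyl 3-(drim-7-en-11-yl)-4,4-bis(trimethylsilyloxy)cyclohexa-1,5-diene-1-carboxylate | COC(=O)C1=CC(C[C@H]2C(C)=CC[C@H]3C(C)(C)CCC[C@]23C)C(O[Si](C)(C)C)(O[Si](C)(C)C)C=C1
F3 | step 7 | methyl 3-(drim-7-en-11-yl)-4-(trimethylsilyloxy)benzoate | COC(=O)c1ccc(O[Si](C)(C)C)c(C[C@H]2C(C)=CC[C@H]3C(C)(C)CCC[C@]23C)c1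
F4 | step 7 | methyl 3-(drim-7-en-11-yl)-4-hydroxybenzoate | COC(=O)c1ccc(O)c(C[C@H]2C(C)=CC[C@H]3C(C)(C)CCC[C@]23C)c1
F5 | step 7 | methyl 3-(drim-7-en-11-yl)-5-formyl-4-hydroxybenzoate | COC(=O)c1cc(C=O)c(O)c(C[C@H]2C(C)=CC[C@H]3C(C)(C)CCC[C@]23C)c1
F6 | step 7 | methyl 3-(drim-7-en-11-yl)-5-(formyloxy)-4-hydroxybenzoate | COC(=O)c1cc(OC=O)c(O)c(C[C@H]2C(C)=CC[C@H]3C(C)(C)CCC[C@]23C)c1
F7 | step 3 | methyl 14,15,16-trinorlabd-8(17)-en-13-oate | COC(=O)CC[C@H]1C(=C)CC[C@H]2C(C)(C)CCC[C@]12C
F8 | step 3 | 8,17-ozonide (spiro-1,2,4-trioxolane at C8) of F7 | COC(=O)CC[C@H]1C3(OCOO3)CC[C@H]2C(C)(C)CCC[C@]12C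
F9 | step 3 | methyl 8-oxo-14,15,16,17-tetranorlabdan-13-oate | COC(=O)CC[C@H]1C(=O)CC[C@H]2C(C)(C)CCC[C@]12C
F10 | step 3 | lithium 7-en-8-olate of F9 | [Li+].COC(=O)CC[C@H]1C([O-])=CC[C@H]2C(C)(C)CCC[C@]12C
F11 | step 3 | methyl 8-(trifluoromethylsulfonyloxy)-14,15,16,17-tetranorlabd-7-en-13-oate | COC(=O)CC[C@H]1C(OS(=O)(=O)C(F)(F)F)=CC[C@H]2C(C)(C)CCC[C@]12C
F12 | step 8 | methyl 4-(benzyloxy)-3-bromo-5-(drim-7-en-11-yl)benzoate | COC(=O)c1cc(Br)c(OCc4ccccc4)c(C[C@H]2C(C)=CC[C@H]3C(C)(C)CCC[C@]23C)c1
F13 | step 8 | methyl 4-(benzyloxy)-3-(benzylideneaminooxy)-5-(drim-7-en-11-yl)benzoate | COC(=O)c1cc(ON=Cc5ccccc5)c(OCc4ccccc4)c(C[C@H]2C(C)=CC[C@H]3C(C)(C)CCC[C@]23C)c1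
F14 | step 8 | methyl 4-(benzyloxy)-3-(drim-7-en-11-yl)-5-hydroxybenzoate | COC(=O)c1cc(O)c(OCc4ccccc4)c(C[C@H]2C(C)=CC[C@H]3C(C)(C)CCC[C@]23C)c1
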